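**Retrosynthetic overview**
1. Target 30 ⇐ macrocyclic alcohol 27, by acylation of the C8 hydroxyl and late unveiling of the C9 ketone.
2. Key disconnection C7–C8: 27 ⇐ seco-aldehyde 26. A samarium ketyl radical at C8 closes the ten-membered ring onto C7 of a 3-(phenylsulfanylmethyl)butenolide, and loss of PhS• creates the exocyclic methylene in the same event.
3. C5–C6: 26 ⇐ vinylogous Mukaiyama aldol of a silyloxyfuran (from tulipalin A) with α-silyloxy aldehyde 16; this sets C5 and C6.
4. C2–C3: 16 ⇐ iodide 9 + (R)-2-methylglycidol (brings C4); 9 ⇐ syn-crotylboration of protected glycolaldehyde (sets C10 and a temporary C9 centre).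
5. Ring order: the γ-lactone ring is carried intact from tulipalin A; the ten-membered carbocycle is formed last, in the radical step.

Assumption: PMB-protected glycolaldehyde 1, (R)-2-methylglycidol 10 and (R)-2-methylbutanoic acid 28 are taken as purchasable; atom labels C1–C15 follow germacranolide numbering (lactone oxygen on C6, C12 lactone carbonyl, C13 exocyclic methylene, ketone at C9, methyls on C4 and C10).

**Route**

Step 1
Reactants: 1 2-[(4-methoxyphenyl)methoxy]acetaldehyde; 2 cis-2-butene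
Product: 6 (2S,3R)-1-[(4-methoxyphenyl)methoxy]-3-methylpent-4-en-2-ol, via (Z)-crotylpotassium 3 (not isolated), via (Z)-crotylbis(isopinocampheyl)borane 4 (not isolated), via borinate ester 5 (not isolated)
Conditions: 2, KOtBu, n-BuLi, THF, −78 to −45 °C; (−)-Ipc2BOMe, −78 °C; BF3·OEt2; 1, −78 °C; then NaOH, H2O2, rt
Reagents that add atoms: none
Why: Brown asymmetric crotylboration through a closed chair Zimmerman–Traxler transition state, in which the Z geometry gives the syn adduct and the isopinocampheyl groups of the (+)-α-pinene series direct attack to the Si face of the aldehyde, setting C9 (S) and C10 (R).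

Step 2
Reactants: 6 homoallylic alcohol
Product: 7 (3R,4S)-5-[(4-methoxyphenyl)methoxy]-3-methyl-4-(triethylsilyloxy)pent-1-ene
Conditions: TESCl, imidazole, DMF, 0 °C to rt
Reagents that add atoms: chlorotriethylsilane (TESCl), CC[Si](Cl)(CC)CC
Why: Standard silylation of the secondary alcohol that touches no stereocentre and gives an ether that lasts until the final acidic oxidation.

Step 3
Reactants: 7 silyl ether
Product: 9 (2S,3R)-5-iodo-1-[(4-methoxyphenyl)methoxy]-3-methyl-2-(triethylsilyloxy)pentane, via B-alkyl-9-BBN adduct 8 (not isolated)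
Conditions: 9-BBN, THF, 0 °C to rt; then NaOMe, I2, MeOH, 0 °C
Reagents that add atoms: iodine (I2), [I][I]
Why: Anti-Markovnikov hydroboration of the terminal alkene followed by Brown base-induced iodinolysis of the primary B–C bond gives the primary iodide without touching C9 or C10.

Step 4
Reactants: 9 iodide; 10 (R)-2-methylglycidol
Product: 14 (2S,6R,7S)-8-[(4-methoxyphenyl)methoxy]-2,6-dimethyl-1,2,7-tris(triethylsilyloxy)octane, via chloromagnesium glycidolate 11 (not isolated), via Grignard reagent 12 (not isolated), via bis(halomagnesium) dialkoxide 13 (not isolated)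
Conditions: 10, i-PrMgCl, THF, −20 °C; 9, Mg, THF, rt; combine, CuI (10 mol %), −30 to 0 °C; then TESOTf, −78 to 0 °C
Reagents that add atoms: triethylsilyl trifluoromethanesulfonate (TESOTf), CC[Si](CC)(CC)OS(=O)(=O)C(F)(F)F
Why: Copper-catalysed Grignard opening of the 2,2-disubstituted epoxide at its CH2 terminus (SN2) leaves the quaternary carbinol carbon untouched, so C4 (S) comes directly from (R)-2-methylglycidol, and both alkoxides are capped in the same flask.

Step 5
Reactants: 14 tris(silyl) ether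
Product: 16 (2S,6R,7S)-8-[(4-methoxyphenyl)methoxy]-2,6-dimethyl-2,7-bis(triethylsilyloxy)octanal, via alkoxydimethylsulfonium chloride 15 (not isolated)
Conditions: (COCl)2, DMSO, CH2Cl2, −78 to −40 °C; then Et3N, −78 to 0 °C
Reagents that add atoms: none
Why: Swern oxidation converts a primary triethylsilyl ether directly into the aldehyde while secondary and tertiary silyl ethers are inert at low temperature, and the aldehyde has no α-hydrogen so C4 cannot epimerise.

Step 6
Reactants: 17 tulipalin A (α-methylene-γ-butyrolactone)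
Product: 20 3-[(phenylsulfanyl)methyl]furan-2(5H)-one, via 3-bromo-3-(bromomethyl)oxolan-2-one 18 (not isolated), via 3-(bromomethyl)furan-2(5H)-one 19 (not isolated)
Conditions: Br2, CH2Cl2, 0 °C to rt; Et3N, 0 °C; then PhSH, Et3N, 0 °C to rt
Reagents that add atoms: benzenethiol, Sc1ccccc1
Why: Bromine addition to the exocyclic alkene, E2 loss of HBr into the ring to give the conjugated butenolide and thiolate displacement of the allylic bromide (any SN2' adduct reverts to the conjugated isomer) are telescoped, and no stereocentre is formed.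

Step 7
Reactants: 16 aldehyde; 20 butenolide sulfide
Product: 22 (5S)-5-[(1R,2S,6R,7S)-1-hydroxy-8-[(4-methoxyphenyl)methoxy]-2,6-dimethyl-2,7-bis(triethylsilyloxy)octyl]-3-[(phenylsulfanyl)methyl]furan-2(5H)-one, via 2-(trimethylsilyloxy)furan 21 (not isolated)
Conditions: 20, TMSOTf, Et3N, CH2Cl2, 0 °C; then 16, BF3·OEt2, −78 °C; aq. NaHCO3
Reagents that add atoms: none
Why: Vinylogous Mukaiyama aldol reaction in which the silyloxyfuran attacks through its γ-carbon in an open transition state that gives the threo (5,6-syn) carbinol, while polar Felkin–Anh control by the non-chelated α-silyloxy group sets C5 anti to the C4 oxygen, giving C5 (R) and C6 (S) with minor diastereomers removed by chromatography.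

Step 8
Reactants: 22 alcohol; 23 isobutyryl chloride
Product: 24 (1R,2S,6R,7S)-8-[(4-methoxyphenyl)methoxy]-2,6-dimethyl-1-[(2S)-5-oxo-4-[(phenylsulfanyl)methyl]-2,5-dihydrofuran-2-yl]-2,7-bis(triethylsilyloxy)octyl 2-methylpropanoate
Conditions: pyridine, DMAP (cat.), CH2Cl2, 0 °C to rt
Reagents that add atoms: none
Why: DMAP-catalysed acylation of the only free hydroxyl installs the C5 isobutyrate early, and pyridine is too weak a base to deprotonate the butenolide γ-position.

Step 9
Reactants: 24 PMB ether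
Product: 25 (1R,2S,6R,7S)-8-hydroxy-2,6-dimethyl-1-[(2S)-5-oxo-4-[(phenylsulfanyl)methyl]-2,5-dihydrofuran-2-yl]-2,7-bis(triethylsilyloxy)octyl 2-methylpropanoate
Conditions: DDQ, CH2Cl2/pH 7 buffer, 0 °C
Reagents that add atoms: none
Why: Oxidative cleavage of the p-methoxybenzyl ether (hydride abstraction, then hydrolysis of the oxocarbenium ion) frees only the C8 hydroxyl, and buffering keeps the silyl ethers intact.

Step 10
Reactants: 25 primary alcohol
Product: 26 (1R,2S,6R,7S)-2,6-dimethyl-8-oxo-1-[(2S)-5-oxo-4-[(phenylsulfanyl)methyl]-2,5-dihydrofuran-2-yl]-2,7-bis(triethylsilyloxy)octyl 2-methylpropanoate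
Conditions: Dess–Martin periodinane, NaHCO3, CH2Cl2, 0 °C to rt
Reagents that add atoms: none
Why: Buffered Dess–Martin oxidation gives the α-silyloxy aldehyde without epimerising C9 or oxidising the sulfide, and the aldehyde is used at once.

Step 11
Reactants: 26 seco-aldehyde
Product: 27 (3aR,4R,5S,6R,10S,11R,11aS)-4-hydroxy-6,10-dimethyl-3-methylidene-2-oxo-5,10-bis(triethylsilyloxy)dodecahydrocyclodeca[b]furan-11-yl 2-methylpropanoate
Conditions: SmI2 (2.5 equiv), THF, 0.002 M, syringe-pump addition of 26, −20 to 0 °C; AcOH, −78 °C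
Reagents that add atoms: none
Why: Proposed new method: SmI2 reduces the aldehyde to a samarium ketyl radical at C8 that attacks the β-carbon C7 of the butenolide, and the resulting α-lactone radical at C11 expels PhS• (reduced by a second SmI2), so ring closure and methylene formation are one radical addition–fragmentation (closest known reactions: SmI2 ketyl–olefin cyclisations onto unsaturated esters and lactones up to eight-membered rings, and radical allylation by addition–fragmentation of allyl sulfides); attack anti to C5 is expected because only then is the forming bond staggered about C6–C7 (about 150° ring torsion), giving the trans-lactone at C7, and C8 (R) is expected from a transition state in which the ketyl O–Sm bridges to the lactone carbonyl with H8 over the ring, the same sense as the polar Felkin–Anh preference of the (9S)-silyloxy group.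

Step 12
Reactants: 27 macrocyclic alcohol; 28 (R)-2-methylbutanoic acid
Product: 29 (3aS,4R,5S,6R,10S,11R,11aS)-6,10-dimethyl-3-methylidene-11-[(2-methylpropanoyl)oxy]-2-oxo-5,10-bis(triethylsilyloxy)dodecahydrocyclodeca[b]furan-4-yl (2R)-2-methylbutanoate
Conditions: DCC, DMAP (cat.), CH2Cl2, 0 °C to rt
Reagents that add atoms: none
Why: Steglich esterification of the single free hydroxyl (the tertiary C4 oxygen is silylated) attaches the ester with retention at C8 and without racemising the α-branched acid at 0 °C.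

Step 13
Reactants: 29 bis(silyl) ether
Product: 30 target CNP0071420.1
Conditions: CrO3, H2SO4, H2O, acetone, 0 °C to rt
Reagents that add atoms: none
Why: Jones oxidation in which the aqueous sulfuric acid hydrolyses both triethylsilyl ethers and hexavalent chromium oxidises the liberated C9 alcohol to the ketone, while the tertiary C4 alcohol cannot be oxidised and the short cold acidic treatment should not epimerise C8 or C10.

**Compound list**

1 | 2-[(4-methoxyphenyl)methoxy]acetaldehyde | COc1ccc(COCC=O)cc1 | starting material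
2 | cis-2-butene | C/C=C\C | starting material
3 | (Z)-crotylpotassium | C/C=C\C[K] | intermediate
4 | (Z)-crotylbis(isopinocampheyl)borane, (+)-α-pinene series | C/C=C\CB([C@@H]1C[C@@H]2C[C@H]([C@H]1C)C2(C)C)[C@@H]3C[C@@H]4C[C@H]([C@H]3C)C4(C)C | intermediate
5 | (2S,3R)-1-[(4-methoxyphenyl)methoxy]-3-methylpent-4-en-2-yl bis(isopinocampheyl)borinate | COc1ccc(COC[C@@H](OB([C@@H]2C[C@@H]3C[C@H]([C@H]2C)C3(C)C)[C@@H]4C[C@@H]5C[C@H]([C@H]4C)C5(C)C)[C@H](C)C=C)cc1 | intermediate
6 | (2S,3R)-1-[(4-methoxyphenyl)methoxy]-3-methylpent-4-en-2-ol | COc1ccc(COC[C@@H](O)[C@H](C)C=C)cc1 | intermediate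
7 | (3R,4S)-5-[(4-methoxyphenyl)methoxy]-3-methyl-4-(triethylsilyloxy)pent-1-ene | COc1ccc(COC[C@@H](O[Si](CC)(CC)CC)[C@H](C)C=C)cc1 | intermediate
8 | 9-[(3R,4S)-5-[(4-methoxyphenyl)methoxy]-3-methyl-4-(triethylsilyloxy)pentyl]-9-borabicyclo[3.3.1]nonane | COc1ccc(COC[C@@H](O[Si](CC)(CC)CC)[C@H](C)CCB2C3CCCC2CCC3)cc1 | intermediate
9 | (2S,3R)-5-iodo-1-[(4-methoxyphenyl)methoxy]-3-methyl-2-(triethylsilyloxy)pentane | COc1ccc(COC[C@@H](O[Si](CC)(CC)CC)[C@H](C)CCI)cc1 | intermediate
10 | (R)-2-methylglycidol, (R)-(2-methyloxiran-2-yl)methanol | C[C@@]1(CO)CO1 | starting material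
11 | chloromagnesium (R)-(2-methyloxiran-2-yl)methoxide | C[C@@]1(CO[Mg]Cl)CO1 | intermediate
12 | [(3R,4S)-5-[(4-methoxyphenyl)methoxy]-3-methyl-4-(triethylsilyloxy)pentyl]magnesium iodide | COc1ccc(COC[C@@H](O[Si](CC)(CC)CC)[C@H](C)CC[Mg]I)cc1 | intermediate
13 | bis(halomagnesium) dialkoxide of (2S,6R,7S)-8-[(4-methoxyphenyl)methoxy]-2,6-dimethyl-7-(triethylsilyloxy)octane-1,2-diol | COc1ccc(COC[C@@H](O[Si](CC)(CC)CC)[C@H](C)CCC[C@](C)(O[Mg]I)CO[Mg]Cl)cc1 | intermediate
14 | (2S,6R,7S)-8-[(4-methoxyphenyl)methoxy]-2,6-dimethyl-1,2,7-tris(triethylsilyloxy)octane | COc1ccc(COC[C@@H](O[Si](CC)(CC)CC)[C@H](C)CCC[C@](C)(O[Si](CC)(CC)CC)CO[Si](CC)(CC)CC)cc1 | intermediate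
15 | alkoxydimethylsulfonium chloride of the C5 oxygen of 14 | COc1ccc(COC[C@@H](O[Si](CC)(CC)CC)[C@H](C)CCC[C@](C)(O[Si](CC)(CC)CC)CO[S+](C)C)cc1.[Cl-] | intermediate
16 | (2S,6R,7S)-8-[(4-methoxyphenyl)methoxy]-2,6-dimethyl-2,7-bis(triethylsilyloxy)octanal | COc1ccc(COC[C@@H](O[Si](CC)(CC)CC)[C@H](C)CCC[C@](C)(O[Si](CC)(CC)CC)C=O)cc1 | intermediate
17 | tulipalin A, 3-methylideneoxolan-2-one | C=C1CCOC1=O | starting material
18 | 3-bromo-3-(bromomethyl)oxolan-2-one (racemic) | BrCC1(Br)CCOC1=O | intermediate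
19 | 3-(bromomethyl)furan-2(5H)-one | BrCC1=CCOC1=O | intermediate
20 | 3-[(phenylsulfanyl)methyl]furan-2(5H)-one | O=C1OCC=C1CSc1ccccc1 | intermediate
21 | 2-(trimethylsilyloxy)-3-[(phenylsulfanyl)methyl]furan | C[Si](C)(C)Oc1occc1CSc1ccccc1 | intermediate
22 | (5S)-5-[(1R,2S,6R,7S)-1-hydroxy-8-[(4-methoxyphenyl)methoxy]-2,6-dimethyl-2,7-bis(triethylsilyloxy)octyl]-3-[(phenylsulfanyl)methyl]furan-2(5H)-one | O=C1O[C@H]([C@@H](O)[C@@](C)(O[Si](CC)(CC)CC)CCC[C@@H](C)[C@H](O[Si](CC)(CC)CC)COCc3ccc(OC)cc3)C=C1CSc2ccccc2 | intermediate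
23 | isobutyryl chloride, 2-methylpropanoyl chloride | CC(C)C(Cl)=O | starting material
24 | (1R,2S,6R,7S)-8-[(4-methoxyphenyl)methoxy]-2,6-dimethyl-1-[(2S)-5-oxo-4-[(phenylsulfanyl)methyl]-2,5-dihydrofuran-2-yl]-2,7-bis(triethylsilyloxy)octyl 2-methylpropanoate | O=C1O[C@H]([C@@H](OC(=O)C(C)C)[C@@](C)(O[Si](CC)(CC)CC)CCC[C@@H](C)[C@H](O[Si](CC)(CC)CC)COCc3ccc(OC)cc3)C=C1CSc2ccccc2 | intermediate
25 | (1R,2S,6R,7S)-8-hydroxy-2,6-dimethyl-1-[(2S)-5-oxo-4-[(phenylsulfanyl)methyl]-2,5-dihydrofuran-2-yl]-2,7-bis(triethylsilyloxy)octyl 2-methylpropanoate | O=C1O[C@H]([C@@H](OC(=O)C(C)C)[C@@](C)(O[Si](CC)(CC)CC)CCC[C@@H](C)[C@H](O[Si](CC)(CC)CC)CO)C=C1CSc2ccccc2 | intermediate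
26 | (1R,2S,6R,7S)-2,6-dimethyl-8-oxo-1-[(2S)-5-oxo-4-[(phenylsulfanyl)methyl]-2,5-dihydrofuran-2-yl]-2,7-bis(triethylsilyloxy)octyl 2-methylpropanoate | O=C1O[C@H]([C@@H](OC(=O)C(C)C)[C@@](C)(O[Si](CC)(CC)CC)CCC[C@@H](C)[C@H](O[Si](CC)(CC)CC)C=O)C=C1CSc2ccccc2 | intermediate
27 | (3aR,4R,5S,6R,10S,11R,11aS)-4-hydroxy-6,10-dimethyl-3-methylidene-2-oxo-5,10-bis(triethylsilyloxy)dodecahydrocyclodeca[b]furan-11-yl 2-methylpropanoate | C=C1C(=O)O[C@H]2[C@H]1[C@@H](O)[C@@H](O[Si](CC)(CC)CC)[C@H](C)CCC[C@](C)(O[Si](CC)(CC)CC)[C@@H]2OC(=O)C(C)C | intermediate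
28 | (R)-2-methylbutanoic acid | OC(=O)[C@H](C)CC | starting material
29 | (3aS,4R,5S,6R,10S,11R,11aS)-6,10-dimethyl-3-methylidene-11-[(2-methylpropanoyl)oxy]-2-oxo-5,10-bis(triethylsilyloxy)dodecahydrocyclodeca[b]furan-4-yl (2R)-2-methylbutanoate | C=C1C(=O)O[C@H]2[C@H]1[C@@H](OC(=O)[C@H](C)CC)[C@@H](O[Si](CC)(CC)CC)[C@H](C)CCC[C@](C)(O[Si](CC)(CC)CC)[C@@H]2OC(=O)C(C)C | intermediate
30 | (3aS,4R,6R,10S,11R,11aS)-10-hydroxy-6,10-dimethyl-3-methylidene-11-[(2-methylpropanoyl)oxy]-2,5-dioxododecahydrocyclodeca[b]furan-4-yl (2R)-2-methylbutanoate (CNP0071420.1) | C=C1C(=O)O[C@H]2[C@H]1[C@@H](OC(=O)[C@H](C)CC)C(=O)[C@H](C)CCC[C@](C)(O)[C@@H]2OC(=O)C(C)C | target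

**Totals and risks**

Total step count: 13. Longest linear sequence: 12 (steps 1–5 and 7–13; step 6 is the side branch).

Most likely to fail, first: step 11. The ten-membered ring closure is beyond precedent in ring size, and pinacol dimerisation, simple reduction of the aldehyde or the wrong C7/C8 diastereomer may win. The fallback sets out from aldehyde 26 and replaces the reductive samarium chemistry by a tin-mediated chain process. Acid 28 is converted with oxalyl bromide into (2R)-2-methylbutanoyl bromide F1, which adds across the aldehyde of 26 under ZnBr2 catalysis (CH2Cl2, −20 °C) to give the 1-bromoalkyl (2R)-2-methylbutanoate F2 (both C8 epimers, which converge at the radical). Irradiation of F2 with Bu3SnSnBu3 in benzene at 0.002 M abstracts bromine; the α-acyloxyalkyl radical at C8 closes onto C7 and the expelled PhS• carries the chain by attacking the ditin. This gives 29 directly with the ester already in place, so the route is rejoined at 29 and step 12 is not needed.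

Second: step 7. Felkin–Anh discrimination between the methyl and methylene groups on the quaternary C4 may be modest, which would erode the C5/C6 selectivity. The fallback sets out from aldehyde 16 and returns at 24, with both new centres set by the reagent. Brown's [(Z)-3-(methoxymethoxy)allyl]bis(isopinocampheyl)borane F3 (from allyl methoxymethyl ether, sec-BuLi, (+)-Ipc2BOMe and BF3·OEt2) adds to the Re face of 16 and gives, after NaOH/H2O2, the syn diol monoether (3S,4R,5S,9R,10S)-11-[(4-methoxyphenyl)methoxy]-3-(methoxymethoxy)-5,9-dimethyl-5,10-bis(triethylsilyloxy)undec-1-en-4-ol F4. Acylation with 23 gives its isobutyrate F5. Me2BBr at −78 °C removes the methoxymethyl group to give the allylic alcohol F6. DCC coupling with 2-[(phenylsulfanyl)methyl]prop-2-enoic acid F7 (from 2-(bromomethyl)acrylic acid, PhSH and Et3N) gives the diene ester F8. Ring-closing metathesis with the second-generation Grubbs catalyst RuCl2(H2IMes)(PCy3)(=CHPh) then closes the butenolide and gives 24.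

Third: step 13. The tertiary silyl ether may hydrolyse slowly, or the acid may cause acyl migration before oxidation. The fallback sets out from 29 and separates the two events under non-acidic oxidation. HF·pyridine in THF/pyridine at 0 °C removes both silyl groups to give the diol (3aR,4R,5S,6R,10S,11R,11aS)-5,10-dihydroxy-6,10-dimethyl-3-methylidene-11-[(2-methylpropanoyl)oxy]-2-oxododecahydrocyclodeca[b]furan-4-yl (2R)-2-methylbutanoate F9. Dess–Martin periodinane with NaHCO3 in CH2Cl2 then oxidises only the secondary C9 alcohol and gives 30.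

**Further compounds**

F1 | step 11 | (2R)-2-methylbutanoyl bromide | BrC(=O)[C@H](C)CC
F2 | step 11 | 1-bromoalkyl ester: (1R,2S,6R,7S)-8-bromo-2,6-dimethyl-8-{[(2R)-2-methylbutanoyl]oxy}-1-[(2S)-5-oxo-4-[(phenylsulfanyl)methyl]-2,5-dihydrofuran-2-yl]-2,7-bis(triethylsilyloxy)octyl 2-methylpropanoate (C8 epimers) | O=C1O[C@H]([C@@H](OC(=O)C(C)C)[C@@](C)(O[Si](CC)(CC)CC)CCC[C@@H](C)[C@H](O[Si](CC)(CC)CC)C(Br)OC(=O)[C@H](C)CC)C=C1CSc2ccccc2
F3 | step 7 | [(Z)-3-(methoxymethoxy)prop-2-enyl]bis(isopinocampheyl)borane, (−)-α-pinene series | COCO/C=C\CB([C@H]1C[C@H]2C[C@@H]([C@@H]1C)C2(C)C)[C@H]3C[C@H]4C[C@@H]([C@@H]3C)C4(C)C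
F4 | step 7 | (3S,4R,5S,9R,10S)-11-[(4-methoxyphenyl)methoxy]-3-(methoxymethoxy)-5,9-dimethyl-5,10-bis(triethylsilyloxy)undec-1-en-4-ol | C=C[C@H](OCOC)[C@@H](O)[C@@](C)(O[Si](CC)(CC)CC)CCC[C@@H](C)[C@H](O[Si](CC)(CC)CC)COCc1ccc(OC)cc1
F5 | step 7 | 4-O-(2-methylpropanoyl) ester of F4 | C=C[C@H](OCOC)[C@@H](OC(=O)C(C)C)[C@@](C)(O[Si](CC)(CC)CC)CCC[C@@H](C)[C@H](O[Si](CC)(CC)CC)COCc1ccc(OC)cc1
F6 | step 7 | 3-hydroxy compound from F5 (methoxymethyl group removed) | C=C[C@H](O)[C@@H](OC(=O)C(C)C)[C@@](C)(O[Si](CC)(CC)CC)CCC[C@@H](C)[C@H](O[Si](CC)(CC)CC)COCc1ccc(OC)cc1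
F7 | step 7 | 2-[(phenylsulfanyl)methyl]prop-2-enoic acid | C=C(CSc1ccccc1)C(=O)O
F8 | step 7 | 3-O-{2-[(phenylsulfanyl)methyl]prop-2-enoyl} ester of F6 | C=C[C@H](OC(=O)C(=C)CSc2ccccc2)[C@@H](OC(=O)C(C)C)[C@@](C)(O[Si](CC)(CC)CC)CCC[C@@H](C)[C@H](O[Si](CC)(CC)CC)COCc1ccc(OC)cc1
F9 | step 13 | (3aR,4R,5S,6R,10S,11R,11aS)-5,10-dihydroxy-6,10-dimethyl-3-methylidene-11-[(2-methylpropanoyl)oxy]-2-oxododecahydrocyclodeca[b]furan-4-yl (2R)-2-methylbutanoate | C=C1C(=O)O[C@H]2[C@H]1[C@@H](OC(=O)[C@H](C)CC)[C@@H](O)[C@H](C)CCC[C@](C)(O)[C@@H]2OC(=O)C(C)C
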